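## Retrosynthetic overview

1. Numbering: C7 is the acetoxy carbon, C8 the aryloxy carbon, C1 the attached carbon of the trimethoxyphenyl ring and C4' the side-chain carbon of the dimethoxyphenoxy ring. The last disconnection is C4'–CH=, a Stille coupling of an aryl bromide with (E)-Bu3SnCH=CHCH2OH, so no protecting group is carried.
2. The key disconnection is C1–C7: Cram-chelate addition of 3,4,5-trimethoxyphenylmagnesium bromide to (R)-2-(4-bromo-2,6-dimethoxyphenoxy)propanal, with the alkoxide acetylated in the same flask. One operation gives the aryl–carbon bond, the C7 stereocentre (threo to C8) and the acetate.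
3. Enabling feature: the C8 ether oxygen alpha to the C7 carbonyl, which closes a five-membered O=C7–C8–O···Mg chelate. It sits on the dimethoxyphenoxy ring, whose two ortho methoxy groups twist the aryl–O bond and keep that oxygen a good donor.
4. C8 comes from ethyl (S)-lactate by Mitsunobu inversion with 4-bromo-2,6-dimethoxyphenol; the ester is taken to the aldehyde with DIBAL-H.
5. No ring is formed in the route: both benzene rings are bought intact.

Key step: step 4

Remark: 4-bromo-2,6-dimethoxyphenol and (E)-3-(tributylstannyl)prop-2-en-1-ol are taken as catalogue compounds (otherwise each is one step away, from 2,6-dimethoxyphenol/NBS and propargyl alcohol/Bu3SnH).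

## Route

Step 1
Reactants: 1 4-bromo-2,6-dimethoxyphenol; 2 ethyl (S)-lactate
Product: 3 ethyl (2R)-2-(4-bromo-2,6-dimethoxyphenoxy)propanoate
Conditions: PPh3, DIAD, THF, 0 °C to rt
Reagents that add atoms: none
Why: Mitsunobu etherification, in which the phenol displaces the lactate oxyphosphonium by SN2 with inversion, so the (S)-lactate should give the (R)-aryl ether that becomes C8.

Step 2
Reactants: 3 ethyl (2R)-2-(4-bromo-2,6-dimethoxyphenoxy)propanoate
Product: 4 (2R)-2-(4-bromo-2,6-dimethoxyphenoxy)propanal
Conditions: DIBAL-H (1.1 equiv), CH2Cl2, −78 °C; MeOH, then aq. Rochelle salt; used crude at once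
Reagents that add atoms: none
Why: Partial DIBAL-H reduction of an ester, in which the aluminium hemiacetal (stabilised at −78 °C by the neighbouring C8 oxygen) collapses to the aldehyde only on work-up, and no bond at C8 is touched so its R configuration is carried over.

Step 3
Reactants: 5 5-bromo-1,2,3-trimethoxybenzene
Product: 6 (3,4,5-trimethoxyphenyl)magnesium bromide (Et2O solution, titrated and used directly)
Conditions: Mg turnings, cat. I2, Et2O, reflux
Reagents that add atoms: magnesium [Mg]
Why: Grignard formation by magnesium insertion into the aryl bromide, run in Et2O and not THF so that the solvent does not compete with the substrate for magnesium in step 4.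

Step 4
Reactants: 4 (2R)-2-(4-bromo-2,6-dimethoxyphenoxy)propanal; 6 (3,4,5-trimethoxyphenyl)magnesium bromide
Product: 8 (1R,2R)-2-(4-bromo-2,6-dimethoxyphenoxy)-1-(3,4,5-trimethoxyphenyl)propyl acetate, via bromomagnesium threo-alkoxide 7 (not isolated)
Conditions: 4, MgBr2·OEt2 (1.5 equiv), CH2Cl2, −78 °C; then 6 (Et2O), −78 °C; then Ac2O, cat. DMAP, −78 °C to rt; aq. NH4Cl
Reagents that add atoms: acetic anhydride CC(=O)OC(C)=O
Why: MgBr2·OEt2 in CH2Cl2 should lock the C7 carbonyl oxygen and the C8 ether oxygen of 4 into a five-membered magnesium chelate, the aryl Grignard 6 then adds to C7 from the chelate face anti to the C8 methyl group (the Re face), and the bromomagnesium alkoxide 7 is acetylated in the same flask by Ac2O/DMAP. The closest known reaction type is the Cram-chelate addition of Grignard reagents to alpha-alkoxy aldehydes, followed by in situ O-acylation of the magnesium alkoxide. No ring of the product is closed; the only ring involved is the transient O=C7–C8–O–Mg chelate. The new stereocentre C7 is set as R by 1,2-induction from the lactate-derived C8 (R) centre, which gives the syn (threo) 7R,8R pair. The step needs the chelate pathway to win over open Felkin–Anh addition, which would give the erythro epimer; this is secured by the non-coordinating solvent, the bidentate Lewis acid and the two ortho methoxy groups of the bromodimethoxyphenoxy ring, which twist the aryl–O bond out of conjugation so that the C8 oxygen keeps ether-like basicity. Addition at −78 °C should outrun enolisation of 4, so C8 is not scrambled.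

Step 5
Reactants: 8 (1R,2R)-2-(4-bromo-2,6-dimethoxyphenoxy)-1-(3,4,5-trimethoxyphenyl)propyl acetate; 9 (E)-3-(tributylstannyl)prop-2-en-1-ol
Product: 10 (1R,2R)-2-{4-[(E)-3-hydroxyprop-1-en-1-yl]-2,6-dimethoxyphenoxy}-1-(3,4,5-trimethoxyphenyl)propyl acetate (target)
Conditions: Pd(P(t-Bu)3)2 (cat.), CsF, 1,4-dioxane, rt to 50 °C
Reagents that add atoms: none
Why: Stille coupling with fluoride activation, in which the bulky electron-rich phosphine permits oxidative addition into the electron-rich aryl bromide, the alkenyl group transfers with retention of its E geometry, and the neutral non-hydrolytic medium should leave the C7 acetate, the free allylic alcohol and both stereocentres untouched.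

## Compound list

1 | 4-bromo-2,6-dimethoxyphenol | COc1cc(Br)cc(OC)c1O | starting material
2 | ethyl (S)-lactate (ethyl (2S)-2-hydroxypropanoate) | C[C@H](O)C(=O)OCC | starting material
3 | ethyl (2R)-2-(4-bromo-2,6-dimethoxyphenoxy)propanoate | CCOC(=O)[C@@H](C)Oc1c(OC)cc(Br)cc1OC | intermediate
4 | (2R)-2-(4-bromo-2,6-dimethoxyphenoxy)propanal | O=C[C@@H](C)Oc1c(OC)cc(Br)cc1OC | intermediate
5 | 5-bromo-1,2,3-trimethoxybenzene | COc1cc(Br)cc(OC)c1OC | starting material
6 | (3,4,5-trimethoxyphenyl)magnesium bromide | COc1cc([Mg]Br)cc(OC)c1OC | intermediate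
7 | bromomagnesium (1R,2R)-2-(4-bromo-2,6-dimethoxyphenoxy)-1-(3,4,5-trimethoxyphenyl)propan-1-olate | COc1cc([C@@H](O[Mg]Br)[C@@H](C)Oc2c(OC)cc(Br)cc2OC)cc(OC)c1OC | intermediate
8 | (1R,2R)-2-(4-bromo-2,6-dimethoxyphenoxy)-1-(3,4,5-trimethoxyphenyl)propyl acetate | COc1cc([C@@H](OC(C)=O)[C@@H](C)Oc2c(OC)cc(Br)cc2OC)cc(OC)c1OC | intermediate
9 | (E)-3-(tributylstannyl)prop-2-en-1-ol | CCCC[Sn](CCCC)(CCCC)/C=C/CO | starting material
10 | (1R,2R)-2-{4-[(E)-3-hydroxyprop-1-en-1-yl]-2,6-dimethoxyphenoxy}-1-(3,4,5-trimethoxyphenyl)propyl acetate | COc1cc([C@@H](OC(C)=O)[C@@H](C)Oc2c(OC)cc(/C=C/CO)cc2OC)cc(OC)c1OC | target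

## Summary

Total step count: 5
Longest linear sequence: 4 steps (1 → 3 → 4 → 8 → 10); step 3 is a one-step side branch.

## Steps most likely to fail

**Step 4 (key step).** The facial selectivity may erode if the aryl ether oxygen or residual ethereal solvent lets the open Felkin–Anh pathway compete with the magnesium chelate, which would give the erythro epimer. Trapping of the hindered alkoxide may also be incomplete. The fallback sets out from ester 3. Transamidation with MeNH(OMe)·HCl/i-PrMgCl (THF, −20 °C) should give the Weinreb amide (2R)-2-(4-bromo-2,6-dimethoxyphenoxy)-N-methoxy-N-methylpropanamide F1. Addition of 6 (THF, 0 °C) then makes the same aryl–C7 bond without any stereochemical demand, as the ketone (2R)-2-(4-bromo-2,6-dimethoxyphenoxy)-1-(3,4,5-trimethoxyphenyl)propan-1-one F2. Felkin–Anh reduction with the bulky, non-chelating K-Selectride (THF, −78 °C; hydride anti to the C8–O bond) should give the threo alcohol (1R,2R)-2-(4-bromo-2,6-dimethoxyphenoxy)-1-(3,4,5-trimethoxyphenyl)propan-1-ol F3. Acetylation with Ac2O/pyridine/cat. DMAP comes back to the route at 8.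

**Step 5.** Oxidative addition into the electron-rich aryl bromide may be slow, which would allow protodestannylation or homocoupling of 9 and fluoride-promoted acetyl transfer to the allylic alcohol. The fallback sets out from 8. Suzuki–Miyaura coupling with commercial (E)-2-[3-(tert-butyldimethylsilyloxy)prop-1-en-1-yl]-4,4,5,5-tetramethyl-1,3,2-dioxaborolane (XPhos Pd G3, K3PO4, THF/H2O, 40 °C) should give the silyl ether (1R,2R)-2-{4-[(E)-3-(tert-butyldimethylsilyloxy)prop-1-en-1-yl]-2,6-dimethoxyphenoxy}-1-(3,4,5-trimethoxyphenyl)propyl acetate F4. Desilylation with HF·pyridine (THF/pyridine, 0 °C), which spares the acetate, comes back at 10.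

**Step 2.** Over-reduction to the primary alcohol may occur, and the alpha-aryloxy aldehyde may lose configurational purity at C8 by enolisation during work-up or handling. The fallback sets out from 3. Exhaustive reduction with LiBH4 (THF/MeOH, 0 °C) should give the configurationally stable alcohol (2R)-2-(4-bromo-2,6-dimethoxyphenoxy)propan-1-ol F5. Oxidation with Dess–Martin periodinane (NaHCO3, CH2Cl2, 0 °C) under neutral conditions comes back at 4, to be used immediately.

## Further compounds

F1 | step 4 | (2R)-2-(4-bromo-2,6-dimethoxyphenoxy)-N-methoxy-N-methylpropanamide | CON(C)C(=O)[C@@H](C)Oc1c(OC)cc(Br)cc1OC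
F2 | step 4 | (2R)-2-(4-bromo-2,6-dimethoxyphenoxy)-1-(3,4,5-trimethoxyphenyl)propan-1-one | COc1cc(C(=O)[C@@H](C)Oc2c(OC)cc(Br)cc2OC)cc(OC)c1OC
F3 | step 4 | (1R,2R)-2-(4-bromo-2,6-dimethoxyphenoxy)-1-(3,4,5-trimethoxyphenyl)propan-1-ol | COc1cc([C@@H](O)[C@@H](C)Oc2c(OC)cc(Br)cc2OC)cc(OC)c1OC
F4 | step 5 | (1R,2R)-2-{4-[(E)-3-(tert-butyldimethylsilyloxy)prop-1-en-1-yl]-2,6-dimethoxyphenoxy}-1-(3,4,5-trimethoxyphenyl)propyl acetate | COc1cc([C@@H](OC(C)=O)[C@@H](C)Oc2c(OC)cc(/C=C/CO[Si](C)(C)C(C)(C)C)cc2OC)cc(OC)c1OC
F5 | step 2 | (2R)-2-(4-bromo-2,6-dimethoxyphenoxy)propan-1-ol | OC[C@@H](C)Oc1c(OC)cc(Br)cc1OC
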